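C1 = quaternary C(CH3)(CO2Me), then C2, C3=C4, C5=C6, O7, C8 (acetal), C9, C10, C11, C12, C13 (quaternary), C14 (CH2). Ring A = C9–C13, ring B = C1–C2–C14–C13–C12, ring C = C2–C3–C4–C5–C13–C14, ring D = C5–C6–O7–C8–C9–C13.
The strategy rests on C4, the single CH between C3 and C5 in the three-carbon bridge of ring C. Removing it leaves a norbornene with a strained C3=C5 alkene. C4 therefore enters last as CBr2, and loss of H6 from the opened allyl cation gives the C3=C4–C5=C6–O7 dienol ether directly.
The C6–O7–C8 link (ring D) is made before the carbocycles. It holds C8 syn to C5, whereas an open C8 group would turn away from C6 through allylic 1,3-strain in the cycloaddition. It also removes the acidity of H9 and avoids a late dialdehyde. The free acetal oxygen carries TBS until the end.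
The norbornene comes from an intramolecular Diels–Alder reaction of the cyclopentadiene C13=C5–C3=C2 with the (E)-enoate C12=C1. The diene comes from dehydration of a tertiary allylic alcohol, itself made by an auxiliary-controlled aldol (C9–C13) of a hex-5-enoyl imide with silylated 2-(hydroxymethyl)cyclopentenone.
Ring order: cyclopentene (bought), then ring D (step 5), rings A and B together (step 9), and ring C by enlargement (step 10).

Key step: step 10

Assumption: the lithium Z-enolate of the N-acyl oxazolidinone reacts with the ketone in its chelated form, on the face used in alkylations, so the (S)-auxiliary gives (R)-C9. If the opposite sense is found, the equally available (R)-auxiliary is used.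

Step 1
Reactants: 1 cyclopent-2-en-1-one; 2 formaldehyde
Product: 3 2-(hydroxymethyl)cyclopent-2-en-1-one
Conditions: 37% aq. HCHO, Bu3P (10 mol %), MeOH–CHCl3, rt
Reagents that add atoms: formaldehyde (2), C=O
Why: Morita–Baylis–Hillman reaction: Bu3P adds to the enone β-carbon (future C3), the phosphonium enolate hydroxymethylates the α-carbon (C5), and loss of the phosphine restores the enone, which places C6 on the future central carbon of the later allyl cation without forming a stereocentre.

Step 2
Reactants: 3 2-(hydroxymethyl)cyclopent-2-en-1-one
Product: 4 2-{[(tert-butyldimethylsilyl)oxy]methyl}cyclopent-2-en-1-one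
Conditions: TBSCl, imidazole, CH2Cl2, 0 °C to rt
Reagents that add atoms: tert-butyldimethylsilyl chloride, CC(C)(C)[Si](C)(C)Cl
Why: Imidazole-promoted silylation masks the primary allylic alcohol so that in step 4 it neither quenches the enolate nor acts as an allylic leaving group.

Step 3
Reactants: 5 (S)-4-benzyl-1,3-oxazolidin-2-one; 6 hex-5-enoyl chloride
Product: 7 (S)-4-benzyl-3-(hex-5-enoyl)-1,3-oxazolidin-2-one
Conditions: n-BuLi, THF, −78 °C; then 6, −78 to 0 °C
Reagents that add atoms: hex-5-enoyl chloride (6), C=CCCCC(=O)Cl
Why: N-Acylation of the lithiated oxazolidinone gives the imide that carries C8–C12 (plus one sacrificial CH2) and the bought stereocentre that will control C9.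

Step 4
Reactants: 7 (S)-4-benzyl-3-(hex-5-enoyl)-1,3-oxazolidin-2-one; 4 silylated enone
Product: 9 aldol adduct (C9 R; both C13 epimers), via lithium Z-enolate 8 (not isolated)
Conditions: LiN(SiMe3)2, THF, −78 °C; 4, −78 °C; AcOH quench at −78 °C
Reagents that add atoms: none
Why: Evans-type auxiliary-controlled aldol addition to a ketone: the chelated Z-enolate 8 is shielded on one face by the benzyl group and adds kinetically 1,2 to the C13 carbonyl, which forms C9–C13 and sets C9 (R), while the cold acidic quench prevents retro-aldol and drift to the conjugate adduct, and the C13 carbinol configuration does not matter because C13 becomes sp2 in step 9.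

Step 5
Reactants: 9 aldol adduct
Product: 11 bicyclic β-hydroxy δ-lactone (ring D closed), via hydroxy imide 10 (not isolated)
Conditions: HF·pyridine, pyridine, THF, 0 °C; then Et3N, DMAP (cat.), CH2Cl2, rt
Reagents that add atoms: none
Why: Buffered fluoride cleaves the primary silyl ether and the freed C6–OH attacks the activated exocyclic imide carbonyl (DMAP-catalysed six-membered lactonisation), which forms O7–C8, releases the auxiliary for recovery and ties C8 to C6 without touching C9.

Step 6
Reactants: 11 lactone
Product: 12 lactol (anomeric mixture)
Conditions: i-Bu2AlH (2.2 equiv), CH2Cl2, −78 °C; aq. potassium sodium tartrate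
Reagents that add atoms: none
Why: Partial reduction of the δ-lactone stops at the tetrahedral aluminium acetal at −78 °C and gives the lactol on work-up, with no other carbonyl group present at this stage and with H9 no longer acidic afterwards.

Step 7
Reactants: 12 lactol
Product: 13 silyl acetal (C8 S and C9 R; OTBS trans to the C10 chain)
Conditions: TBSCl, imidazole, DMF, 0 °C
Reagents that add atoms: tert-butyldimethylsilyl chloride, CC(C)(C)[Si](C)(C)Cl
Why: Selective silylation of the equilibrating lactol at its less hindered equatorial hydroxyl (the tertiary C13–OH does not react with TBSCl) sets C8 trans to the C10 chain as in the target and gives a base-stable acetal, the minor anomer being removed by chromatography.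

Step 8
Reactants: 13 silyl acetal; 14 methyl methacrylate
Product: 15 (E)-enoate
Conditions: 14 (10 equiv), RuCl2(H2IMes)(=CH-C6H4-2-Oi-Pr) (second-generation Hoveyda–Grubbs catalyst, 5 mol %), CH2Cl2, 40 °C
Reagents that add atoms: methyl methacrylate (14), C=C(C)C(=O)OC
Why: Olefin cross-metathesis between the terminal alkene and the electron-poor 1,1-disubstituted methacrylate, which does not homodimerise, should give the trisubstituted enoate with the thermodynamically preferred E geometry, the hindered trisubstituted ring alkene staying inert.

Step 9
Reactants: 15 (E)-enoate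
Product: 18 tetracyclic norbornene ester (C3=C5 alkene; C6–OH and C8 aldehyde masked together as the cyclic silyl acetal), via tertiary mesylate 16 (not isolated), via cyclopentadiene 17 (not isolated)
Conditions: MsCl, Et3N, CH2Cl2, −30 to 0 °C; aqueous wash, solvent switch to toluene, BHT (cat.), 100 °C
Reagents that add atoms: none
Why: The tertiary allylic mesylate ionises to the C13–C5–C3 allyl cation, whose central carbon carries C6, so only H14 or H2 is lost (H9 is pseudo-equatorial and lies near the nodal plane) and a cyclopentadiene results; thermal 1,5-hydrogen shifts interconvert the diene isomers, and only 17, with the tether on diene terminus C13, can reach the enoate in an intramolecular Diels–Alder reaction (type 1, three-atom tether), in which the pseudo-axial C10 chain fixed by C9 selects the diene face (sets C13 and C2), the short tether forces C11 exo and so CO2Me endo, and suprafacial addition to the (E)-alkene sets C12 and C1 with CH3 cis to C11.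

Step 10
Reactants: 18 tetracyclic norbornene ester; 19 bromoform
Product: 22 C4-bromo bicyclo[3.2.1]octadiene dienol ether, via dibromocyclopropane 20 (not isolated), via bromoallyl cation 21 (not isolated)
Conditions: 19 (4 equiv), KOt-Bu (8 equiv), pentane, −20 °C to rt
Reagents that add atoms: bromoform (19), BrC(Br)Br
Why: KOt-Bu α-eliminates HBr from 19, and singlet CBr2 adds in one step ([2+1] addition) to C3=C5, the only alkene of 18, forming C3–C4 and C4–C5 in 20. The bromine of 20 that points toward C14 is cis to the C3–C2 and C5–C13 ring bonds, so its departure is concerted with the allowed disrotatory inward opening of the old C3–C5 bond (Woodward–Hoffmann–DePuy rule), is driven by release of cyclopropane and norbornane strain, and gives the 2-bromoallyl cation 21 (C3–C4(Br)–C5). The closest known reaction type is the dihalocarbene ring expansion of norbornenes to 3,4-dihalobicyclo[3.2.1]oct-2-enes, ended here by E1 proton loss instead of halide return. Ring C (C2–C3–C4–C5–C13–C14) is therefore closed by ring enlargement, that is by insertion of C4 into a five-membered ring, and not by an exo or endo cyclisation mode. The facial selectivity needed, exo attack syn to C14, is secured by the C1–C12 bridge and its endo CO2Me, which cover the endo face; the stereocentres this sets at C3 and C5 are transient, and 22 contains no new stereocentre. The regioselectivity of proton loss is secured by the substrate: C13 is quaternary and H2 is a bridgehead hydrogen, so only the pseudo-axial H6 of ring D is aligned with the cation at C5 and excess base removes it to give C3=C4(Br)–C5=C6–O7, while the neopentyl ester without α-hydrogen and the silyl acetal tolerate KOt-Bu.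

Step 11
Reactants: 22 C4-bromo dienol ether
Product: 23 debrominated dienol ether silyl acetal
Conditions: Pd(PPh3)4 (5 mol %), HCO2H, Et3N (excess), DMF, 60 °C
Reagents that add atoms: none
Why: Palladium-catalysed formate hydrogenolysis of an alkenyl bromide: oxidative addition of zerovalent palladium to C4–Br, exchange of bromide for formate, decarboxylation to the palladium hydride and reductive elimination replace Br by H with the diene retained, and the amine-buffered medium spares the dienol ether and the silyl acetal.

Step 12
Reactants: 23 dienol ether silyl acetal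
Product: 24 lactol (equatorial anomer)
Conditions: Bu4NF, AcOH (1 equiv each), THF, 0 °C
Reagents that add atoms: none
Why: Acetic-acid-buffered fluoride cleaves the Si–O bond and not the C8–O bond, so the lactol is freed with retention at C8 under nearly neutral conditions that disfavour ring opening to the dienol aldehyde.

Step 13
Reactants: 24 lactol; 25 3-methylbutanoyl chloride
Product: 26 target CNP0315847.1
Conditions: 25, pyridine, DMAP (cat.), CH2Cl2, −20 °C
Reagents that add atoms: 3-methylbutanoyl chloride (25), CC(C)CC(Cl)=O
Why: DMAP-catalysed O-acylation of the lactol at low temperature should be faster than its ring–chain tautomerism and occurs at oxygen, so C8 keeps its configuration (acyloxy equatorial, trans to C10, cis to H9), and any axial anomer is acylated more slowly because of its 1,3-diaxial contact with C12.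

Compound list
1 | cyclopent-2-en-1-one | O=C1C=CCC1 | starting material
2 | formaldehyde (37% aqueous) | C=O | starting material
3 | 2-(hydroxymethyl)cyclopent-2-en-1-one | O=C1CCC=C1CO | intermediate
4 | 2-{[(tert-butyldimethylsilyl)oxy]methyl}cyclopent-2-en-1-one | O=C1CCC=C1CO[Si](C)(C)C(C)(C)C | intermediate
5 | (S)-4-benzyl-1,3-oxazolidin-2-one | O=C1N[C@@H](Cc2ccccc2)CO1 | starting material
6 | hex-5-enoyl chloride | C=CCCCC(=O)Cl | starting material
7 | (S)-4-benzyl-3-(hex-5-enoyl)-1,3-oxazolidin-2-one | C=CCCCC(=O)N1[C@@H](Cc2ccccc2)COC1=O | intermediate
8 | lithium (Z)-enolate of 7 | C=CCC/C=C(\[O-])N1[C@@H](Cc2ccccc2)COC1=O.[Li+] | intermediate (not isolated)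
9 | (4S)-4-benzyl-3-[(2R)-2-(1-hydroxy-2-{[(tert-butyldimethylsilyl)oxy]methyl}cyclopent-2-en-1-yl)hex-5-enoyl]-1,3-oxazolidin-2-one (C13 epimers, both used) | C=CCC[C@@H](C(=O)N1[C@@H](Cc2ccccc2)COC1=O)C1(O)CCC=C1CO[Si](C)(C)C(C)(C)C | intermediate
10 | hydroxy imide, the primary alcohol from 9 | C=CCC[C@@H](C(=O)N1[C@@H](Cc2ccccc2)COC1=O)C1(O)CCC=C1CO | intermediate (not isolated)
11 | (4R)-4-(but-3-en-1-yl)-4a-hydroxy-4,4a,5,6-tetrahydrocyclopenta[c]pyran-3(1H)-one (C13 epimers) | C=CCC[C@H]1C(=O)OCC2=CCCC12O | intermediate
12 | (4R)-4-(but-3-en-1-yl)-3,4,5,6-tetrahydrocyclopenta[c]pyran-3,4a(1H)-diol (lactol, anomeric mixture) | C=CCC[C@H]1C(O)OCC2=CCCC12O | intermediate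
13 | (3S,4R)-4-(but-3-en-1-yl)-3-[(tert-butyldimethylsilyl)oxy]-3,4,5,6-tetrahydrocyclopenta[c]pyran-4a(1H)-ol | C=CCC[C@H]1[C@H](O[Si](C)(C)C(C)(C)C)OCC2=CCCC12O | intermediate
14 | methyl methacrylate | C=C(C)C(=O)OC | starting material
15 | methyl (2E)-5-{(3S,4R)-3-[(tert-butyldimethylsilyl)oxy]-4a-hydroxy-1,3,4,4a,5,6-hexahydrocyclopenta[c]pyran-4-yl}-2-methylpent-2-enoate | COC(=O)/C(C)=C/CC[C@H]1[C@H](O[Si](C)(C)C(C)(C)C)OCC2=CCCC12O | intermediate
16 | tertiary allylic mesylate of 15 | COC(=O)/C(C)=C/CC[C@H]1[C@H](O[Si](C)(C)C(C)(C)C)OCC2=CCCC12OS(C)(=O)=O | intermediate (not isolated)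
17 | methyl (2E)-5-{(3S,4R)-3-[(tert-butyldimethylsilyl)oxy]-1,3,4,5-tetrahydrocyclopenta[c]pyran-4-yl}-2-methylpent-2-enoate (reactive diene isomer C13=C5–C3=C2) | COC(=O)/C(C)=C/CC[C@H]1[C@H](O[Si](C)(C)C(C)(C)C)OCC2=C1CC=C2 | intermediate (not isolated)
18 | tetracyclic norbornene ester: C3=C5 alkene, C5–C6H2–O7–C8H(OTBS)–C9 ring D, CO2Me endo and CH3 exo on C1, C11 exo on C12, OTBS trans to C10 | COC(=O)[C@]1(C)[C@@H]2C=C3CO[C@@H](O[Si](C)(C)C(C)(C)C)[C@@H]4CC[C@@H]1[C@]34C2 | intermediate (key-step precursor)
19 | bromoform | BrC(Br)Br | starting material
20 | exo gem-dibromocyclopropane on C3–C5 of 18 | COC(=O)[C@]1(C)[C@@H]2[C@H]5C(Br)(Br)[C@]53CO[C@@H](O[Si](C)(C)C(C)(C)C)[C@@H]4CC[C@@H]1[C@]34C2 | intermediate (not isolated)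
21 | 2-bromoallyl cation C3–C4(Br)–C5 with bromide counter-ion | COC(=O)[C@]1(C)[C@@H]2[CH+]C(Br)=C3CO[C@@H](O[Si](C)(C)C(C)(C)C)[C@@H]4CC[C@@H]1[C@]34C2.[Br-] | intermediate (not isolated)
22 | C4-bromo bicyclo[3.2.1]octadiene dienol ether, C8–OTBS | COC(=O)[C@]1(C)[C@@H]2C=C(Br)C3=CO[C@@H](O[Si](C)(C)C(C)(C)C)[C@@H]4CC[C@@H]1[C@]34C2 | intermediate (key-step product)
23 | debrominated dienol ether, C8–OTBS | COC(=O)[C@]1(C)[C@@H]2C=CC3=CO[C@@H](O[Si](C)(C)C(C)(C)C)[C@@H]4CC[C@@H]1[C@]34C2 | intermediate
24 | C8 lactol (equatorial anomer drawn) | COC(=O)[C@]1(C)[C@@H]2C=CC3=CO[C@@H](O)[C@@H]4CC[C@@H]1[C@]34C2 | intermediate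
25 | 3-methylbutanoyl chloride | CC(C)CC(Cl)=O | starting material
26 | CNP0315847.1 | COC(=O)[C@]1(C)[C@@H]2C=CC3=CO[C@@H](OC(=O)CC(C)C)[C@@H]4CC[C@@H]1[C@]34C2 | target

Total step count: 13. Longest linear sequence: 12 steps (1 to 26 through steps 1, 2 and 4–13).

Steps most likely to fail

Step 10. Three things may go wrong.
- Carbene transfer to the hindered, inductively deactivated trisubstituted alkene may be slow.
- The allyl cation may be captured by tert-butoxide or bromide before it loses H6.
- The excess alkoxide may attack the ester.

Fallback: carbene transfer and elimination are separated, and both are run without alkoxide. Compound 18 is heated with PhHgCBr3 in benzene at 80 °C, a neutral thermal source of CBr2. The adduct opens as before, but the cation is now closed by bromide return on the exo face of C3. This gives the isolable allylic dibromide F1. DBU in toluene (or AgBF4 and 2,6-di-tert-butylpyridine) then removes H6 in a vinylogous 1,4-dehydrobromination, and the route is rejoined at 22.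

Step 4. Four things may go wrong.
- Proton transfer from the enolisable ketone to the enolate may compete with addition.
- The aldol may reverse on warming.
- Conjugate addition may compete with carbonyl addition.
- The facial bias may erode.

Fallback: the enolate is generated reductively instead of with base. Compound 7 is converted through its dibutylboron enolate (Bu2BOTf, i-Pr2NEt, then NBS, CH2Cl2, −78 °C) into the α-bromo imide F2, either C9 epimer of which serves. SmI2 (2 equiv, THF, −78 °C) in the presence of 4 reduces the C–Br bond to a chelated trivalent samarium enolate (samarium Reformatsky reaction). This enolate is non-basic and strongly oxophilic, and it should add irreversibly to the ketone under the same auxiliary control. The route is rejoined at 9.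

Step 13. Ring–chain tautomerism of the dienol hemiacetal to the open aldehyde during acylation, followed by ketonisation, may consume the lactol, and anomeric control may be lost.

Further compounds
F1 | step 10 | allylic dibromide (exo C3–Br, C4–Br, C4=C5) | COC(=O)[C@]1(C)[C@@H]2[C@@H](Br)C(Br)=C3CO[C@@H](O[Si](C)(C)C(C)(C)C)[C@@H]4CC[C@@H]1[C@]34C2
F2 | step 4 | (4S)-4-benzyl-3-(2-bromohex-5-enoyl)-1,3-oxazolidin-2-one | C=CCCC(Br)C(=O)N1[C@@H](Cc2ccccc2)COC1=O
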